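Read everything in percent of the solid substrate charged; flasks with different charges then compare directly.

- spring: solid substrate 0.040 M; gas phase 3.7 mM (held); run made earlier
- flask: solid substrate 0.020 M; gas phase 3.7 mM (held); time 20 min

spring run (percent of the solid substrate charged)

| time / min | target / % | solid substrate / % |
|---|---|---|
| 0.833 | 0.6 | 90.2 |
| 1.50 | 2.4 | 82.8 |
| 2.50 | 6.2 | 71.4 |
| 3.00 | 7.1 | 66.8 |
| 4.00 | 10.6 | 55.2 |
| 5.00 | 13.5 | 44.6 |
| 6.00 | 16.8 | 33.7 |

(standard deviation of a reading: 0.5 percentage points)

- given per volume of solution although it is solid: solid substrate
- the numbers in the tables scatter with a standard deviation of 0.5 percentage points
- at the start none of the gas phase is in solution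
- at the start none of the solid substrate is in solution

You take over the flask: solid substrate stirred under the held gas. These are the questions for when you come back:

1. amount of target at 20 min, in percent of the solid substrate charged
2. concentration of dissolved gas in solution at 5.0 min, in percent of saturation
3. the change that raises the amount of target at 20 min, in percent of the solid substrate charged most ("none" if none brings more than 2 percentage points) (elm / birch / alder / cedar / none)
4. amount of target at 20 min, in percent of the solid substrate charged, after alder

- elm: doubling the saturation concentration of gas phase, all else as stated
- birch: doubling the transfer coefficient of the gas phase, all else as stated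
- alder: doubling the dissolution coefficient of the solid substrate, all else as stated
- cedar: doubling the solubility of the solid substrate, all else as stated

The gas is held, so balance the solid substrate. At the last spring reading, 6.00 min:

target / solid lost = 16.8% / 66.3% = 25.3%

Call this the target share, the target formed per solid lost; chemists say selectivity. The spring solid fell at a steady pace, and your flask holds half the spring charge:

clearing time = 0.020 M / 4.37 mM/min = 4.57 min

That is shorter than 20 min. So my reckoning is that no solid stands in the flask when you come, and target is about 25.3%. The other 74.7% is something else. Do not touch the gas supply: the share was read at 3.7 mM, the level this flask holds.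

The forecast differs: 98% target, 5.5% for the gas, none as best change and 98.5% after alder, since “conversion is nearly complete by 20 min”.

The flask gives 26.6% target at 20 min, and its dissolved gas stands at 70.8% of saturation at 5.0 min. The best change is elm, with a gain of 17 percentage points, and alder leaves 21.2% target.

    gas phase ⇌ dissolved gas, rate k1*(csat - [dissolved gas]) (kL = 0.0160 /s)
    starting material + dissolved gas → target (k = 5.10 /M/s)
    starting material → side product (k = 0.0280 /s)
    2 starting material → homo dimer (k = 0.710 /M/s)
    solid substrate ⇌ starting material, rate k5*(cs5 - [starting material]) while solid is left; crystals form when [starting material] > cs5 (solubility = 12.0 mM, k = 0.00720 /s)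

In the flask the solid stands at 0% at 20.0 min, so the flask's target share is 26.6%, against the 25.3% read from the spring run. The main reason for the flask's share is that starting material passes into side product: the flask without that step gives 64.2% target, against 26.6%. The neighbour flask at 0.012 M also keeps 0% of its charge, so the spring share puts its target at 25.3%, and that neighbour flask gives 25.4%.

The readings are calculated for an exercise; the scatter is artificial.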